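**Retrosynthetic overview**

1. The target is an acetylphloroglucinol (ring B) joined through two CH2 bridges to two identical rings A. The last disconnections are the C-acetyl group on the only free carbon of ring B, then three benzyl ethers on ring B and one ethyl ether on each ring A.
2. The strategy rests on the substitution pattern of ring A. C1 (butyryl) and C6 (oxygen) map onto an acyl-alkyne; C2 (OH), C3 (methyl), C4 (OMe) and C5 (bridge carbon) map onto a 1,1,3-trioxygenated diene. Bonds C5–C6 and C1–C2 are cut in both rings A at once.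
3. The partners are a bis-diene already hung on tris(benzyloxy) ring B through the bridge carbons, and 1-ethoxyhex-1-yn-3-one, made from ethoxyacetylene and butanal.
4. The bis-diene comes from a bis(β-methoxy enoate), this from a bis(β-keto ester), this from a ring B dipropanoic acid plus methyl propanoate, and the acid from the ring B dialdehyde, Meldrum's acid and phloroglucinol. The arms are grown from the aldehyde because a 2,4,6-trialkoxybenzyl halide would ionise and self-condense.
5. Ring order: ring B is bought as phloroglucinol, the two rings A are closed together in the key step, and no other ring is formed.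

Key step: step 9

Assumption: the enol ether and ketene acetal geometries are drawn for the expected major isomers; they are erased on aromatisation and do not affect the product.

**Route**

Step 1
Reactants: 1 phloroglucinol
Product: 2 2,4,6-trihydroxybenzene-1,3-dicarbaldehyde
Conditions: POCl3 (2.3 equiv), DMF, EtOAc, 0 °C to rt; then H2O, 50 °C
Reagents that add atoms: N,N-dimethylformamide CN(C)C=O; water O
Why: Twofold Vilsmeier–Haack formylation of the very electron-rich triol; with a little over two equivalents of the chloroiminium salt the doubly deactivated ring should stop at the dialdehyde.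

Step 2
Reactants: 2 2,4,6-trihydroxybenzene-1,3-dicarbaldehyde
Product: 3 2,4,6-tris(benzyloxy)benzene-1,3-dicarbaldehyde
Conditions: BnBr (3.6 equiv), K2CO3, DMF, 60 °C
Reagents that add atoms: benzyl bromide BrCc1ccccc1
Why: Williamson etherification; the two formyl groups draw electron density from the last ring carbon, so O-benzylation should win over the C-benzylation that troubles phloroglucinol itself.

Step 3
Reactants: 3 2,4,6-tris(benzyloxy)benzene-1,3-dicarbaldehyde; 4 Meldrum's acid (2,2-dimethyl-1,3-dioxane-4,6-dione)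
Product: 7 3,3'-[2,4,6-tris(benzyloxy)-1,3-phenylene]dipropanoic acid, via bis(arylidene Meldrum's acid) 5 (not isolated), via bis(benzyl Meldrum's acid) 6 (not isolated)
Conditions: HCO2H–Et3N (5:2), 95 °C; then H2O, 95 °C; aq HCl
Reagents that add atoms: water O
Why: Knoevenagel condensation at both aldehydes, conjugate hydride transfer from formate and hydrolytic decarboxylation (reductive Knoevenagel homologation) should give the two propanoic acid arms without passing through a 2,4,6-trialkoxybenzyl cation or halide.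

Step 4
Reactants: 7 3,3'-[2,4,6-tris(benzyloxy)-1,3-phenylene]dipropanoic acid; 8 methyl propanoate
Product: 11 dimethyl 5,5'-[2,4,6-tris(benzyloxy)-1,3-phenylene]bis(2-methyl-3-oxopentanoate) (mixture of diastereomers), via bis(acyl imidazolide) 9 (not isolated), via lithium enolate of methyl propanoate 10 (not isolated)
Conditions: 7, CDI (2.2 equiv), THF, rt; 8 (8 equiv), LiN(i-Pr)2 (8 equiv), THF, −78 °C; combine at −78 °C; aq NH4Cl
Reagents that add atoms: none
Why: Crossed Claisen condensation of an acyl imidazolide with a preformed ester lithium enolate; excess enolate deprotonates the liberated imidazole and the product, which protects the β-keto ester from a second addition.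

Step 5
Reactants: 11 dimethyl 5,5'-[2,4,6-tris(benzyloxy)-1,3-phenylene]bis(2-methyl-3-oxopentanoate)
Product: 13 dimethyl (2E,2'E)-5,5'-[2,4,6-tris(benzyloxy)-1,3-phenylene]bis(3-methoxy-2-methylpent-2-enoate), via bis(dimethyl ketal) 12 (not isolated)
Conditions: HC(OMe)3, MeOH, H2SO4 (cat.), rt; then PPTS (cat.), PhMe, 100 °C
Reagents that add atoms: trimethyl orthoformate COC(OC)OC
Why: Acid-catalysed ketalisation by the orthoformate followed by loss of methanol gives the conjugated β-methoxy enoate (O-methylation of a 2-substituted β-keto ester); any deconjugated or Z isomer converges on the same dienolate in step 6.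

Step 6
Reactants: 13 dimethyl (2E,2'E)-5,5'-[2,4,6-tris(benzyloxy)-1,3-phenylene]bis(3-methoxy-2-methylpent-2-enoate)
Product: 15 1,3,5-tris(benzyloxy)-2,4-bis[(2Z,4Z)-3,5-dimethoxy-4-methyl-5-(trimethylsilyloxy)penta-2,4-dien-1-yl]benzene, via dilithium bis(dienolate) 14 (not isolated)
Conditions: LiN(i-Pr)2 (2.6 equiv), THF, −78 °C; TMSCl, −78 °C to rt; hexane, filtration under Ar; used crude
Reagents that add atoms: chlorotrimethylsilane C[Si](C)(C)Cl
Why: The γ-CH2 of each (E)-β-methoxy enoate lies cis to the ester and is removed by the amide base, and O-silylation of the extended enolate gives the 1-silyloxy-1,3-dimethoxydiene with the benzylic CH2 anti to C2 of the diene (standard silyl ketene acetal formation from β-alkoxy enoates).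

Step 7
Reactants: 16 ethoxyacetylene; 17 butanal
Product: 19 rac-1-ethoxyhex-1-yn-3-ol, via lithium ethoxyacetylide 18 (not isolated)
Conditions: n-BuLi, THF, −78 °C; then 17; aq NH4Cl; Et3N-washed silica
Reagents that add atoms: none
Why: 1,2-Addition of a lithium acetylide to an aldehyde; the new carbinol centre is racemic and is removed in step 8.

Step 8
Reactants: 19 rac-1-ethoxyhex-1-yn-3-ol
Product: 20 1-ethoxyhex-1-yn-3-one
Conditions: MnO2 (activated, excess), CH2Cl2, rt
Reagents that add atoms: none
Why: MnO2 oxidation of a propargylic alcohol under neutral conditions, which avoids the acid-induced Meyer–Schuster rearrangement of the alkoxy-ynol.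

Step 9
Reactants: 15 1,3,5-tris(benzyloxy)-2,4-bis[(2Z,4Z)-3,5-dimethoxy-4-methyl-5-(trimethylsilyloxy)penta-2,4-dien-1-yl]benzene; 20 1-ethoxyhex-1-yn-3-one
Product: 23 1,3,5-tris(benzyloxy)-2,4-bis[(3-butanoyl-2-ethoxy-4-hydroxy-6-methoxy-5-methylphenyl)methyl]benzene, via bis(cyclohexa-1,4-diene) adduct 21 (not isolated), via bis(aryl silyl ether) 22 (not isolated)
Conditions: 20 (3.5 equiv), PhMe, 70 °C; then 1 M HCl, THF, rt
Reagents that add atoms: none
Why: Proposed new method: each diene terminus C5 (the CH carrying the bridge CH2) should attack the ethoxy-bearing β-carbon of 20, and the resulting allenolate carbon C1 then bonds to the dioxygenated carbon C2, either in one asynchronous [4+2] event or as a Mukaiyama–Michael addition followed by 6-exo-trig closure onto the silyloxy(methoxy)carbenium ion. The closest known reaction type is the cycloaddition–aromatisation of 1-silyloxy-1,3-dialkoxybutadienes with ynones and alkynoates, which has not been run with a 3-alkoxy-ynone or twice on one substrate. Each ring A therefore closes as a six-membered carbocycle through the C5–C6 and C1–C2 bonds to give the cyclohexa-1,4-diene 21; loss of methanol across C2 and C5 aromatises it to the aryl silyl ether 22, and dilute acid frees the C2 phenol of 23. No stereocentre survives, so only regiochemistry has to be controlled. The head-to-tail orientation follows from polar matching: the largest HOMO coefficient of the diene lies at C5, remote from the ketene acetal, and the carbonyl and the ethoxy lone pair both polarise the ynone so that its electrophilic carbon is the one bearing ethoxy. The bath is held at 70 °C, below the range in which 1-ethoxyalkynes extrude ethene, and the two arms should react independently.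

Step 10
Reactants: 23 1,3,5-tris(benzyloxy)-2,4-bis[(3-butanoyl-2-ethoxy-4-hydroxy-6-methoxy-5-methylphenyl)methyl]benzene
Product: 24 2,4-bis[(3-butanoyl-2,4-dihydroxy-6-methoxy-5-methylphenyl)methyl]benzene-1,3,5-triol
Conditions: BCl3 (12 equiv), C6HMe5 (10 equiv), CH2Cl2, −78 °C to rt; MeOH then H2O
Reagents that add atoms: none
Why: Chelation-directed ether cleavage: BCl3 bound between the butyryl carbonyl and the flanking ethoxy oxygen lets chloride remove the ethyl group, and the same Lewis acid cleaves the benzyl ethers while pentamethylbenzene traps the benzyl cations; the C4 methyl ether has no neighbouring carbonyl and should persist.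

Step 11
Reactants: 24 2,4-bis[(3-butanoyl-2,4-dihydroxy-6-methoxy-5-methylphenyl)methyl]benzene-1,3,5-triol
Product: 25 1-{3,5-bis[(3-butanoyl-2,4-dihydroxy-6-methoxy-5-methylphenyl)methyl]-2,4,6-trihydroxyphenyl}ethan-1-one (CNP0184345.0)
Conditions: Ac2O (1.2 equiv), BF3·OEt2, 1,4-dioxane, rt; then aq NaOAc, MeOH, 40 °C
Reagents that add atoms: acetic anhydride CC(=O)OC(C)=O
Why: Friedel–Crafts C-acetylation of a phloroglucinol nucleus (O-acylation and Fries shift under BF3); ring B holds the only unsubstituted aromatic carbon of 24, so the acetyl group has one place to go.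

**Compound list**

1 | phloroglucinol | Oc1cc(O)cc(O)c1 | starting material
2 | 2,4,6-trihydroxybenzene-1,3-dicarbaldehyde | O=Cc1c(O)cc(O)c(C=O)c1O | intermediate
3 | 2,4,6-tris(benzyloxy)benzene-1,3-dicarbaldehyde | O=Cc1c(OCc2ccccc2)cc(OCc2ccccc2)c(C=O)c1OCc1ccccc1 | intermediate
4 | Meldrum's acid | CC1(C)OC(=O)CC(=O)O1 | starting material
5 | bis(arylidene Meldrum's acid) from 3 | CC1(C)OC(=O)C(=Cc2c(OCc3ccccc3)cc(OCc3ccccc3)c(C=C3C(=O)OC(C)(C)OC3=O)c2OCc2ccccc2)C(=O)O1 | intermediate
6 | bis(benzyl Meldrum's acid) from 5 | CC1(C)OC(=O)C(Cc2c(OCc3ccccc3)cc(OCc3ccccc3)c(CC3C(=O)OC(C)(C)OC3=O)c2OCc2ccccc2)C(=O)O1 | intermediate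
7 | 3,3'-[2,4,6-tris(benzyloxy)-1,3-phenylene]dipropanoic acid | OC(=O)CCc1c(OCc2ccccc2)cc(OCc2ccccc2)c(CCC(O)=O)c1OCc1ccccc1 | intermediate
8 | methyl propanoate | CCC(=O)OC | starting material
9 | bis(acyl imidazolide) of 7 | O=C(CCc1c(OCc2ccccc2)cc(OCc2ccccc2)c(CCC(=O)n2ccnc2)c1OCc1ccccc1)n1ccnc1 | intermediate
10 | lithium enolate of methyl propanoate | [Li+].CC=C([O-])OC | intermediate
11 | dimethyl 5,5'-[2,4,6-tris(benzyloxy)-1,3-phenylene]bis(2-methyl-3-oxopentanoate), mixture of diastereomers | COC(=O)C(C)C(=O)CCc1c(OCc2ccccc2)cc(OCc2ccccc2)c(CCC(=O)C(C)C(=O)OC)c1OCc1ccccc1 | intermediate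
12 | bis(dimethyl ketal) of 11 | COC(=O)C(C)C(OC)(OC)CCc1c(OCc2ccccc2)cc(OCc2ccccc2)c(CCC(OC)(OC)C(C)C(=O)OC)c1OCc1ccccc1 | intermediate
13 | dimethyl (2E,2'E)-5,5'-[2,4,6-tris(benzyloxy)-1,3-phenylene]bis(3-methoxy-2-methylpent-2-enoate) | COC(=O)/C(C)=C(/OC)CCc1c(OCc2ccccc2)cc(OCc2ccccc2)c(CC/C(OC)=C(/C)C(=O)OC)c1OCc1ccccc1 | intermediate
14 | dilithium bis(dienolate) of 13 | c1c(OCc2ccccc2)c(C/C=C(\OC)/C(C)=C(/OC)[O-])c(OCc2ccccc2)c(C/C=C(\OC)/C(C)=C(/OC)[O-])c1OCc1ccccc1.[Li+].[Li+] | intermediate
15 | 1,3,5-tris(benzyloxy)-2,4-bis[(2Z,4Z)-3,5-dimethoxy-4-methyl-5-(trimethylsilyloxy)penta-2,4-dien-1-yl]benzene | c1c(OCc2ccccc2)c(C/C=C(\OC)/C(C)=C(/OC)O[Si](C)(C)C)c(OCc2ccccc2)c(C/C=C(\OC)/C(C)=C(/OC)O[Si](C)(C)C)c1OCc1ccccc1 | intermediate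
16 | ethoxyacetylene | C#COCC | starting material
17 | butanal | CCCC=O | starting material
18 | lithium ethoxyacetylide | [Li]C#COCC | intermediate
19 | rac-1-ethoxyhex-1-yn-3-ol | CCCC(O)C#COCC | intermediate
20 | 1-ethoxyhex-1-yn-3-one | CCCC(=O)C#COCC | intermediate
21 | bis(cyclohexa-1,4-diene) adduct, mixture of diastereomers | c1c(OCc2ccccc2)c(CC2C(OCC)=C(C(=O)CCC)C(OC)(O[Si](C)(C)C)C(C)=C2OC)c(OCc2ccccc2)c(CC2C(OCC)=C(C(=O)CCC)C(OC)(O[Si](C)(C)C)C(C)=C2OC)c1OCc1ccccc1 | intermediate
22 | bis(aryl trimethylsilyl ether) of 23 | c1c(OCc2ccccc2)c(Cc2c(OC)c(C)c(O[Si](C)(C)C)c(C(=O)CCC)c2OCC)c(OCc2ccccc2)c(Cc2c(OC)c(C)c(O[Si](C)(C)C)c(C(=O)CCC)c2OCC)c1OCc1ccccc1 | intermediate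
23 | 1,3,5-tris(benzyloxy)-2,4-bis[(3-butanoyl-2-ethoxy-4-hydroxy-6-methoxy-5-methylphenyl)methyl]benzene | c1c(OCc2ccccc2)c(Cc2c(OC)c(C)c(O)c(C(=O)CCC)c2OCC)c(OCc2ccccc2)c(Cc2c(OC)c(C)c(O)c(C(=O)CCC)c2OCC)c1OCc1ccccc1 | intermediate
24 | 2,4-bis[(3-butanoyl-2,4-dihydroxy-6-methoxy-5-methylphenyl)methyl]benzene-1,3,5-triol | CCCC(=O)c1c(O)c(C)c(OC)c(Cc2c(O)cc(O)c(Cc3c(O)c(C)c(OC)c(C(=O)CCC)c3O)c2O)c1O | intermediate
25 | 1-{3,5-bis[(3-butanoyl-2,4-dihydroxy-6-methoxy-5-methylphenyl)methyl]-2,4,6-trihydroxyphenyl}ethan-1-one | CCCC(=O)c1c(O)c(C)c(OC)c(Cc2c(O)c(Cc3c(O)c(C)c(OC)c(C(=O)CCC)c3O)c(O)c(C(C)=O)c2O)c1O | target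

**Step count**

Total: 11 steps. Longest linear sequence: 9 steps (steps 1–6, 9, 10, 11); steps 7 and 8 form the ynone branch.

**Steps most likely to fail**

Step 9. The push–pull ynone may be too weak an electrophile, so that the diene is lost by silyl transfer or protodesilylation before either bond forms. Alternatively, conjugate addition may be followed by expulsion of ethoxide instead of ring closure. The fallback uses known chemistry and turns the easy ionisation of the trialkoxybenzyl position to advantage. It sets out from dialdehyde 3, which NaBH4 in THF–MeOH should reduce to [2,4,6-tris(benzyloxy)-1,3-phenylene]dimethanol F1. Acid-catalysed Friedel–Crafts benzylation (p-TsOH cat., CH2Cl2, 0 °C) of an excess of aspidinol, 1-(2,6-dihydroxy-4-methoxy-3-methylphenyl)butan-1-one F2, at its only free ring carbon should give 1,3,5-tris(benzyloxy)-2,4-bis[(3-butanoyl-2,4-dihydroxy-6-methoxy-5-methylphenyl)methyl]benzene F3. Hydrogenolysis (H2, Pd/C, EtOAc) then removes the benzyl groups, and the route is rejoined at 24.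

Step 10. Once the C2 oxygen is tied to boron and to the carbonyl, removal of the ethyl group on the second ortho oxygen may be slow. Forcing it risks loss of the hindered C4 methyl ether and acid-induced migration of the methylene bridges. The fallback stages the deprotection with two orthogonal modes. It sets out from 23, where hydrogenolysis (H2, Pd/C, EtOAc–MeOH) should give 2,4-bis[(3-butanoyl-2-ethoxy-4-hydroxy-6-methoxy-5-methylphenyl)methyl]benzene-1,3,5-triol F4 without any Lewis acid. The ethyl ethers are then cleaved by magnesium chelation and iodide attack (MgI2·OEt2, PhMe–THF, 60 °C), which acts only next to the carbonyl, and the route is rejoined at 24.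

Step 11. O-acetylation of the seven phenols may outrun C-acylation, and the Fries shift to the one free carbon may stall, leaving mixed phenyl acetates. The fallback is a Houben–Hoesch acylation, whose nitrilium electrophile cannot O-acylate. It sets out from 24; MeCN, ZnCl2 and HCl gas in Et2O at 0 °C should give the ring B ketimine, 1-{3,5-bis[(3-butanoyl-2,4-dihydroxy-6-methoxy-5-methylphenyl)methyl]-2,4,6-trihydroxyphenyl}ethan-1-imine F5, as its hydrochloride. Warm water hydrolyses it, and the route is rejoined at 25.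

**Further compounds**

F1 | step 9 | [2,4,6-tris(benzyloxy)-1,3-phenylene]dimethanol | OCc1c(OCc2ccccc2)cc(OCc2ccccc2)c(CO)c1OCc1ccccc1
F2 | step 9 | aspidinol, 1-(2,6-dihydroxy-4-methoxy-3-methylphenyl)butan-1-one | CCCC(=O)c1c(O)cc(OC)c(C)c1O
F3 | step 9 | 1,3,5-tris(benzyloxy)-2,4-bis[(3-butanoyl-2,4-dihydroxy-6-methoxy-5-methylphenyl)methyl]benzene | c1c(OCc2ccccc2)c(Cc2c(OC)c(C)c(O)c(C(=O)CCC)c2O)c(OCc2ccccc2)c(Cc2c(OC)c(C)c(O)c(C(=O)CCC)c2O)c1OCc1ccccc1
F4 | step 10 | 2,4-bis[(3-butanoyl-2-ethoxy-4-hydroxy-6-methoxy-5-methylphenyl)methyl]benzene-1,3,5-triol | c1c(O)c(Cc2c(OC)c(C)c(O)c(C(=O)CCC)c2OCC)c(O)c(Cc2c(OC)c(C)c(O)c(C(=O)CCC)c2OCC)c1O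
F5 | step 11 | 1-{3,5-bis[(3-butanoyl-2,4-dihydroxy-6-methoxy-5-methylphenyl)methyl]-2,4,6-trihydroxyphenyl}ethan-1-imine | CCCC(=O)c1c(O)c(C)c(OC)c(Cc2c(O)c(Cc3c(O)c(C)c(OC)c(C(=O)CCC)c3O)c(O)c(C(C)=N)c2O)c1O
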